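**Strategy.** The 1,2-dioxane (O1–O2–C3–C4–C5–C6) is disconnected at C6–O1 and O2–C3: it is one O2 molecule bridging C6, a methyl-branched tertiary C–H carbon, and C3, the β-carbon of a 2-methyl-2-enoate (C1–C3). An evolved non-heme iron, 2-oxoglutarate-dependent endoperoxidase is asked to insert O2 there in one operation, closing the ring and setting C2, C3 and C6. The precursor is the acyclic (2E)-2,17-dienoic acid with the C10 methyl branch and the C14 tertiary peroxide in place. The C14 peroxide is masked as a 2-methoxypropan-2-yl peroxyketal so that no free hydroperoxide meets divalent iron. The precursor is assembled from citronellyl bromide, (R)-3-bromo-2-methylpropan-1-ol and (R)-linalool.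

Key step: step 14

Remark 1: C6 is carried as a 1:1 epimer mixture (racemic 3) because the key step passes through a planar C6 radical; if the evolved enzyme accepts only one epimer, enantiopure (R)- or (S)-citronellyl bromide replaces 3 with no other change.

Remark 2: the spatial arrangement at C10 and C14 never changes after it is set; the descriptors switch (C10: R in 1–4 and 25, S in 5–24; C14: S in 15–20, R in 21–25) only because the CIP ranking of the neighbours changes.

Step 1
Reactants: 1 (R)-3-bromo-2-methylpropan-1-ol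
Product: 2 [(2R)-3-bromo-2-methylpropoxy](tert-butyl)dimethylsilane
Conditions: TBSCl, imidazole, CH2Cl2, 0 °C → rt
Reagents that add atoms: tert-butyldimethylsilyl chloride, CC(C)(C)[Si](C)(C)Cl
Why: Imidazole-promoted O-silylation masks the hydroxyl so that the bromide can be turned into a Grignard reagent; the stereocentre is not involved.

Step 2
Reactants: 2 [(2R)-3-bromo-2-methylpropoxy](tert-butyl)dimethylsilane; 3 (±)-citronellyl bromide
Product: 5 tert-butyl(dimethyl){[(2S)-2,6,10-trimethylundec-9-en-1-yl]oxy}silane (C6 epimers), via Grignard reagent 4 (not isolated)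
Conditions: Mg, I2 (cat.), THF, 45 °C; then 3, Li2CuCl4 (3 mol %), THF, −10 °C → rt
Reagents that add atoms: none
Why: Kochi-type copper-catalysed sp3–sp3 cross-coupling of a primary Grignard reagent with an unbranched primary bromide should form C8–C9 directly as a saturated bond, so no alkene has to be reduced here, and the C10 centre, β to magnesium, is configurationally stable.

Step 3
Reactants: 5 tert-butyl(dimethyl){[(2S)-2,6,10-trimethylundec-9-en-1-yl]oxy}silane (C6 epimers); 6 ethyl 2-(triphenyl-λ5-phosphanylidene)propanoate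
Product: 8 ethyl (2E,10S)-11-{[tert-butyl(dimethyl)silyl]oxy}-2,6,10-trimethylundec-2-enoate (C6 epimers), via aldehyde 7 (not isolated)
Conditions: O3, CH2Cl2, −78 °C; PPh3, −78 °C → rt; then 6, CH2Cl2, rt → 40 °C
Reagents that add atoms: none
Why: Ozonolysis of the only alkene with reductive work-up, followed in the same flask by a Wittig reaction with a stabilised α-methyl ylide, should give the (2E)-trisubstituted enoate, since such ylides place the ester trans to the chain.

Step 4
Reactants: 8 ethyl (2E,10S)-11-{[tert-butyl(dimethyl)silyl]oxy}-2,6,10-trimethylundec-2-enoate (C6 epimers)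
Product: 9 ethyl (2E,10S)-11-bromo-2,6,10-trimethylundec-2-enoate (C6 epimers)
Conditions: Ph3PBr2, CH2Cl2, 0 °C → rt
Reagents that add atoms: dibromotriphenylphosphorane, BrP(Br)(c1ccccc1)(c1ccccc1)c1ccccc1
Why: Appel-type direct conversion of a primary silyl ether into the bromide (silyl transfer to bromide, then SN2 displacement on the alkoxyphosphonium ion) is known for primary tert-butyldimethylsilyl ethers and leaves the conjugated ester alone.

Step 5
Reactants: 9 ethyl (2E,10S)-11-bromo-2,6,10-trimethylundec-2-enoate (C6 epimers)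
Product: 10 [(2S,9E)-11-ethoxy-2,6,10-trimethyl-11-oxoundec-9-en-1-yl]triphenylphosphonium bromide (C6 epimers)
Conditions: PPh3, MeCN, 90 °C (sealed tube)
Reagents that add atoms: triphenylphosphine, c1ccc(cc1)P(c1ccccc1)c1ccccc1
Why: SN2 quaternisation of triphenylphosphine by the primary bromide (phosphonium salt formation) is slowed by the β-branch, which the temperature compensates, and the α-methyl enoate is a poor acceptor for the phosphine.

Step 6
Reactants: 11 (R)-linalool
Product: 12 (3R)-3,7-dimethyloct-6-ene-1,3-diol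
Conditions: 9-BBN, THF, 0 °C → rt; then NaOH, H2O2, H2O, 0 °C → rt
Reagents that add atoms: hydrogen peroxide, OO
Why: Anti-Markovnikov hydroboration–oxidation, in which 9-BBN reacts with the monosubstituted vinyl group far faster than with the trisubstituted alkene; the carbinol stereocentre is untouched.

Step 7
Reactants: 12 (3R)-3,7-dimethyloct-6-ene-1,3-diol
Product: 14 (2R)-2-methyl-2-(4-methylpent-3-en-1-yl)oxetane, via monotosylate 13 (not isolated)
Conditions: TsCl, pyridine, CH2Cl2, 0 °C; then KOtBu, THF, 0 °C → rt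
Reagents that add atoms: none
Why: Selective sulfonylation of the primary hydroxyl and intramolecular Williamson etherification (4-exo-tet) by the tertiary alkoxide close the oxetane without breaking the C–O bond at the stereocentre, so configuration is retained.

Step 8
Reactants: 14 (2R)-2-methyl-2-(4-methylpent-3-en-1-yl)oxetane
Product: 15 (3S)-3-hydroperoxy-3,7-dimethyloct-6-en-1-ol
Conditions: H2O2 (anhydrous, in Et2O), TMSOTf, Et2O, −78 °C → 0 °C
Reagents that add atoms: hydrogen peroxide, OO
Why: Lewis-acid-promoted perhydrolysis of a 2,2-disubstituted oxetane, in which H2O2 attacks the activated ring at the tertiary carbon opposite the departing oxygen (borderline SN2, inversion), should set the C14 peroxide centre in the configuration the target needs from (R)-linalool, while the trisubstituted alkene could only take part through an unfavourable 5-endo closure.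

Step 9
Reactants: 15 (3S)-3-hydroperoxy-3,7-dimethyloct-6-en-1-ol
Product: 17 (3S)-3-[(2-methoxypropan-2-yl)peroxy]-3,7-dimethyloct-6-en-1-ol, via bis-ketal 16 (not isolated)
Conditions: 2-methoxypropene (excess), PPTS (cat.), CH2Cl2, 0 °C; then MeOH, 0 °C, short, Et3N quench
Reagents that add atoms: 2-methoxypropene, COC(C)=C
Why: Acid-catalysed ketalisation of both O–H groups by the enol ether is followed by methanolysis with the same catalyst, which should remove the ordinary mixed ketal on the alcohol much faster than the monoperoxyketal, whose peroxy oxygen is a poor base and a poor donor.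

Step 10
Reactants: 17 (3S)-3-[(2-methoxypropan-2-yl)peroxy]-3,7-dimethyloct-6-en-1-ol
Product: 18 (3S)-3-[(2-methoxypropan-2-yl)peroxy]-3,7-dimethyloct-6-enal
Conditions: Dess–Martin periodinane, NaHCO3, CH2Cl2, 0 °C → rt
Reagents that add atoms: none
Why: Dess–Martin oxidation under buffered, non-basic conditions should give the β-peroxy aldehyde without β-elimination and without touching the peroxyketal or the alkene; the aldehyde is used at once.

Step 11
Reactants: 10 [(2S,9E)-11-ethoxy-2,6,10-trimethyl-11-oxoundec-9-en-1-yl]triphenylphosphonium bromide (C6 epimers); 18 (3S)-3-[(2-methoxypropan-2-yl)peroxy]-3,7-dimethyloct-6-enal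
Product: 20 ethyl (2E,10S,11Z,14S)-14-[(2-methoxypropan-2-yl)peroxy]-2,6,10,14,18-pentamethylnonadeca-2,11,17-trienoate (C6 epimers), via ylide 19 (not isolated)
Conditions: NaN(SiMe3)2 (1.0 equiv), THF, −78 °C → 0 °C; then 18, THF, −78 °C → −20 °C
Reagents that add atoms: none
Why: Wittig olefination with a non-stabilised, salt-free ylide at low temperature, conditions that peroxyketal-protected peroxy aldehydes are known to survive, should form C11=C12 faster than the aldehyde enolises; the Z/E ratio does not matter because the alkene is reduced next.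

Step 12
Reactants: 20 ethyl (2E,10S,11Z,14S)-14-[(2-methoxypropan-2-yl)peroxy]-2,6,10,14,18-pentamethylnonadeca-2,11,17-trienoate (C6 epimers)
Product: 21 ethyl (2E,10S,14R)-14-[(2-methoxypropan-2-yl)peroxy]-2,6,10,14,18-pentamethylnonadeca-2,17-dienoate (C6 epimers)
Conditions: 2-nitrobenzenesulfonylhydrazide, Et3N, CH2Cl2, rt
Reagents that add atoms: none
Why: Diimide reduction transfers H2 concertedly to the 1,2-disubstituted alkene faster than to the trisubstituted C17=C18 alkene or the conjugated trisubstituted enoate and does not cleave O–O bonds; the reaction is stopped when 20 is consumed and any over-reduced material is removed on AgNO3-impregnated silica.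

Step 13
Reactants: 21 ethyl (2E,10S,14R)-14-[(2-methoxypropan-2-yl)peroxy]-2,6,10,14,18-pentamethylnonadeca-2,17-dienoate (C6 epimers)
Product: 22 (2E,10S,14R)-14-[(2-methoxypropan-2-yl)peroxy]-2,6,10,14,18-pentamethylnonadeca-2,17-dienoic acid (C6 epimers)
Conditions: LiOH·H2O, THF/MeOH/H2O, rt → 35 °C; then 0.5 M HCl to pH 5, 0 °C
Reagents that add atoms: lithium hydroxide, [Li+].[OH-]
Why: Saponification (acyl–oxygen cleavage) of the ethyl ester, to which the peroxyketal and the fully substituted dialkyl peroxide are inert; the brief, cold acidification to pH 5 should keep the peroxyketal.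

Step 14
Reactants: 22 (2E,10S,14R)-14-[(2-methoxypropan-2-yl)peroxy]-2,6,10,14,18-pentamethylnonadeca-2,17-dienoic acid (C6 epimers)
Product: 23 (2R)-2-[(3S,6R)-6-{(4S,8R)-8-[(2-methoxypropan-2-yl)peroxy]-4,8,12-trimethyltridec-11-en-1-yl}-6-methyl-1,2-dioxan-3-yl]propanoic acid
Conditions: evolved non-heme iron, 2-oxoglutarate-dependent endoperoxidase (verruculogen-synthase-type scaffold), (NH4)2Fe(SO4)2 (divalent iron), 2-oxoglutaric acid, L-ascorbic acid, O2 (air), 50 mM HEPES pH 7.5, 5% DMSO, 25 °C
Reagents that add atoms: dioxygen, O=O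
Why: Proposed new method: the tetravalent iron-oxo species that the enzyme forms from divalent iron, 2-oxoglutarate and O2 abstracts the tertiary C6–H of 22, the planar C6 radical captures a second O2, and the C6–O1–O2 peroxyl radical adds to C3 of the enoate before an active-site tyrosine, re-reduced by ascorbate, delivers a hydrogen atom to C2. The closest known reaction type is enzymatic endoperoxide formation by non-heme iron, 2-oxoglutarate-dependent oxygenases of the verruculogen-synthase type and by prostaglandin H synthase, neither of which has been shown on an acyclic terpenoid enoate. The 1,2-dioxane (O1–O2–C3–C4–C5–C6) closes 6-exo-trig through the O2–C3 bond, with C2 left outside the ring. C6 is set by the face of the planar radical that the pocket leaves open to O2 (so both C6 epimers of 22 converge), C3 by the enoate face held toward the peroxyl radical, and C2 by the position of the hydrogen-donating tyrosine relative to the (2E)-enoate, while C10 and C14 are not touched. The step needs site selectivity for C6–H over the tertiary C10–H and the allylic C–H bonds at C16 and on the C18 methyl groups, and facial control at three centres; the substrate contributes only the carboxylate anchor that fixes the register of the chain, the weak tertiary C–H bond and the six-atom C6-to-C3 spacing, so the rest must come from directed evolution. The C14 peroxide is presented as a peroxyketal so that it is no more reactive toward the ferrous centre than the endoperoxide being formed.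

Step 15
Reactants: 23 (2R)-2-[(3S,6R)-6-{(4S,8R)-8-[(2-methoxypropan-2-yl)peroxy]-4,8,12-trimethyltridec-11-en-1-yl}-6-methyl-1,2-dioxan-3-yl]propanoic acid
Product: 24 methyl (2R)-2-[(3S,6R)-6-{(4S,8R)-8-[(2-methoxypropan-2-yl)peroxy]-4,8,12-trimethyltridec-11-en-1-yl}-6-methyl-1,2-dioxan-3-yl]propanoate
Conditions: Me3SiCHN2, toluene/MeOH (4:1), 0 °C → rt
Reagents that add atoms: trimethylsilyldiazomethane, C[Si](C)(C)C=[N+]=[N-]
Why: Diazomethane-type O-methylation of the carboxylic acid under neutral conditions should leave both peroxides, the alkene and the three new stereocentres alone.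

Step 16
Reactants: 24 methyl (2R)-2-[(3S,6R)-6-{(4S,8R)-8-[(2-methoxypropan-2-yl)peroxy]-4,8,12-trimethyltridec-11-en-1-yl}-6-methyl-1,2-dioxan-3-yl]propanoate
Product: 25 methyl (2R)-2-[(3S,6R)-6-[(4R,8R)-8-hydroperoxy-4,8,12-trimethyltridec-11-en-1-yl]-6-methyl-1,2-dioxan-3-yl]propanoate
Conditions: AcOH/THF/H2O (4:2:1), rt
Reagents that add atoms: none
Why: Mild acid hydrolysis of the monoperoxyketal is the standard release of a hydroperoxide from its 2-methoxypropan-2-yl derivative, and the 1,2-dioxane, the methyl ester and the trisubstituted alkene are inert to aqueous acetic acid.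

**Compound list**

1 | (R)-3-bromo-2-methylpropan-1-ol | OC[C@@H](C)CBr | starting material
2 | [(2R)-3-bromo-2-methylpropoxy](tert-butyl)dimethylsilane | CC(C)(C)[Si](C)(C)OC[C@@H](C)CBr | intermediate
3 | (±)-citronellyl bromide (8-bromo-2,6-dimethyloct-2-ene) | CC(C)=CCCC(C)CCBr | starting material
4 | bromo{(2R)-3-{[tert-butyl(dimethyl)silyl]oxy}-2-methylpropyl}magnesium | CC(C)(C)[Si](C)(C)OC[C@@H](C)C[Mg]Br | intermediate
5 | tert-butyl(dimethyl){[(2S)-2,6,10-trimethylundec-9-en-1-yl]oxy}silane (C6 epimers) | CC(C)(C)[Si](C)(C)OC[C@@H](C)CCCC(C)CCC=C(C)C | intermediate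
6 | ethyl 2-(triphenyl-λ5-phosphanylidene)propanoate | CCOC(=O)C(C)=P(c1ccccc1)(c1ccccc1)c1ccccc1 | starting material
7 | (8S)-9-{[tert-butyl(dimethyl)silyl]oxy}-4,8-dimethylnonanal (C4 epimers) | O=CCCC(C)CCC[C@H](C)CO[Si](C)(C)C(C)(C)C | intermediate
8 | ethyl (2E,10S)-11-{[tert-butyl(dimethyl)silyl]oxy}-2,6,10-trimethylundec-2-enoate (C6 epimers) | CCOC(=O)/C(C)=C/CCC(C)CCC[C@H](C)CO[Si](C)(C)C(C)(C)C | intermediate
9 | ethyl (2E,10S)-11-bromo-2,6,10-trimethylundec-2-enoate (C6 epimers) | CCOC(=O)/C(C)=C/CCC(C)CCC[C@H](C)CBr | intermediate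
10 | [(2S,9E)-11-ethoxy-2,6,10-trimethyl-11-oxoundec-9-en-1-yl]triphenylphosphonium bromide (C6 epimers) | CCOC(=O)/C(C)=C/CCC(C)CCC[C@H](C)C[P+](c1ccccc1)(c1ccccc1)c1ccccc1.[Br-] | intermediate
11 | (R)-linalool | C=C[C@](C)(O)CCC=C(C)C | starting material
12 | (3R)-3,7-dimethyloct-6-ene-1,3-diol | OCC[C@](C)(O)CCC=C(C)C | intermediate
13 | (3R)-3-hydroxy-3,7-dimethyloct-6-en-1-yl 4-methylbenzenesulfonate | Cc1ccc(cc1)S(=O)(=O)OCC[C@](C)(O)CCC=C(C)C | intermediate
14 | (2R)-2-methyl-2-(4-methylpent-3-en-1-yl)oxetane | C[C@@]1(CCC=C(C)C)CCO1 | intermediate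
15 | (3S)-3-hydroperoxy-3,7-dimethyloct-6-en-1-ol | OCC[C@@](C)(OO)CCC=C(C)C | intermediate
16 | 2-methoxy-2-{[(3S)-3-[(2-methoxypropan-2-yl)peroxy]-3,7-dimethyloct-6-en-1-yl]oxy}propane | COC(C)(C)OCC[C@@](C)(OOC(C)(C)OC)CCC=C(C)C | intermediate
17 | (3S)-3-[(2-methoxypropan-2-yl)peroxy]-3,7-dimethyloct-6-en-1-ol | OCC[C@@](C)(OOC(C)(C)OC)CCC=C(C)C | intermediate
18 | (3S)-3-[(2-methoxypropan-2-yl)peroxy]-3,7-dimethyloct-6-enal | O=CC[C@@](C)(OOC(C)(C)OC)CCC=C(C)C | intermediate
19 | ethyl (2E,10S)-2,6,10-trimethyl-11-(triphenyl-λ5-phosphanylidene)undec-2-enoate (C6 epimers) | CCOC(=O)/C(C)=C/CCC(C)CCC[C@H](C)C=P(c1ccccc1)(c1ccccc1)c1ccccc1 | intermediate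
20 | ethyl (2E,10S,11Z,14S)-14-[(2-methoxypropan-2-yl)peroxy]-2,6,10,14,18-pentamethylnonadeca-2,11,17-trienoate (C6 epimers) | CCOC(=O)/C(C)=C/CCC(C)CCC[C@H](C)/C=C\C[C@](C)(CCC=C(C)C)OOC(C)(C)OC | intermediate
21 | ethyl (2E,10S,14R)-14-[(2-methoxypropan-2-yl)peroxy]-2,6,10,14,18-pentamethylnonadeca-2,17-dienoate (C6 epimers) | CCOC(=O)/C(C)=C/CCC(C)CCC[C@H](C)CCC[C@](C)(CCC=C(C)C)OOC(C)(C)OC | intermediate
22 | (2E,10S,14R)-14-[(2-methoxypropan-2-yl)peroxy]-2,6,10,14,18-pentamethylnonadeca-2,17-dienoic acid (C6 epimers) | OC(=O)/C(C)=C/CCC(C)CCC[C@H](C)CCC[C@](C)(CCC=C(C)C)OOC(C)(C)OC | intermediate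
23 | (2R)-2-[(3S,6R)-6-{(4S,8R)-8-[(2-methoxypropan-2-yl)peroxy]-4,8,12-trimethyltridec-11-en-1-yl}-6-methyl-1,2-dioxan-3-yl]propanoic acid | OC(=O)[C@H](C)[C@@H]1CC[C@@](C)(CCC[C@H](C)CCC[C@](C)(CCC=C(C)C)OOC(C)(C)OC)OO1 | intermediate
24 | methyl (2R)-2-[(3S,6R)-6-{(4S,8R)-8-[(2-methoxypropan-2-yl)peroxy]-4,8,12-trimethyltridec-11-en-1-yl}-6-methyl-1,2-dioxan-3-yl]propanoate | COC(=O)[C@H](C)[C@@H]1CC[C@@](C)(CCC[C@H](C)CCC[C@](C)(CCC=C(C)C)OOC(C)(C)OC)OO1 | intermediate
25 | methyl (2R)-2-[(3S,6R)-6-[(4R,8R)-8-hydroperoxy-4,8,12-trimethyltridec-11-en-1-yl]-6-methyl-1,2-dioxan-3-yl]propanoate | COC(=O)[C@H](C)[C@@H]1CC[C@@](C)(CCC[C@H](C)CCC[C@](C)(CCC=C(C)C)OO)OO1 | target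

**Step count and risk**

Total step count: 16. Longest linear sequence: 11 steps (steps 1–5 or steps 6–10, then steps 11–16).

Steps most likely to fail:

Step 14 (Proposed new method). Hydrogen abstraction may occur at C10–H or at allylic positions instead of C6–H, the faces of O2 capture, peroxyl addition and hydrogen delivery may not be controlled, or the ferrous centre may cleave the peroxides by one-electron reduction. The fallback uses known chemistry throughout, sets out from 17 (with 1 and 18) and returns at 25. It takes the C6 peroxide from a second portion of 17, which already has the required configuration, and closes the ring by conjugate addition of a hydroperoxide instead of by C–H oxidation. Ozonolysis of 17 (O3, CH2Cl2/MeOH, −78 °C; Me2S) and Wittig reaction with methyl 2-(triphenyl-λ5-phosphanylidene)propanoate should give methyl (2E,6S)-8-hydroxy-6-[(2-methoxypropan-2-yl)peroxy]-2,6-dimethyloct-2-enoate F1, which Dess–Martin periodinane oxidises to methyl (2E,6S)-6-[(2-methoxypropan-2-yl)peroxy]-2,6-dimethyl-8-oxooct-2-enoate F2. Separately, 1 and PPh3 give [(2R)-3-hydroxy-2-methylpropyl]triphenylphosphonium bromide F3, and a Mitsunobu reaction with 1-phenyl-1H-tetrazole-5-thiol gives {(2S)-2-methyl-3-[(1-phenyl-1H-tetrazol-5-yl)sulfanyl]propyl}triphenylphosphonium bromide F4. The ylide of F4 (NaN(SiMe3)2) and F2 should give methyl (2E,6S,8Z,10S)-6-[(2-methoxypropan-2-yl)peroxy]-2,6,10-trimethyl-11-[(1-phenyl-1H-tetrazol-5-yl)sulfanyl]undeca-2,8-dienoate F5, which (NH4)6Mo7O24/H2O2 oxidises to the corresponding sulfone, methyl (2E,6S,8Z,10S)-6-[(2-methoxypropan-2-yl)peroxy]-2,6,10-trimethyl-11-[(1-phenyl-1H-tetrazol-5-yl)sulfonyl]undeca-2,8-dienoate F6. Julia–Kocienski olefination of F6 with 18 (KN(SiMe3)2, DME, −60 °C) should give methyl (2E,6S,8Z,10R,11E,14S)-6,14-bis[(2-methoxypropan-2-yl)peroxy]-2,6,10,14,18-pentamethylnonadeca-2,8,11,17-tetraenoate F7. Diimide as in step 12 saturates both disubstituted alkenes to give methyl (2E,6R,10R,14R)-6,14-bis[(2-methoxypropan-2-yl)peroxy]-2,6,10,14,18-pentamethylnonadeca-2,17-dienoate F8. Aqueous acetic acid as in step 16 then frees methyl (2E,6R,10R,14R)-6,14-dihydroperoxy-2,6,10,14,18-pentamethylnonadeca-2,17-dienoate F9. Et2NH in CF3CH2OH closes the 1,2-dioxane by 6-exo conjugate addition of the C6 hydroperoxide to C3 and should give 25 together with its C2 and C3 diastereomers, from which it is separated by HPLC.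

Step 9. The peroxyketal may be lost together with the alcohol ketal during methanolysis, or the intermediate may close to a 1,2,4-trioxepane. The fallback sets out from 15 and returns at 17. Lipase-catalysed acetylation (immobilised Candida antarctica lipase B, vinyl acetate, MTBE), which acylates the primary alcohol but should not accept the tertiary hydroperoxide, gives (3S)-3-hydroperoxy-3,7-dimethyloct-6-en-1-yl acetate F10. Ketalisation with 2-methoxypropene and PPTS gives (3S)-3-[(2-methoxypropan-2-yl)peroxy]-3,7-dimethyloct-6-en-1-yl acetate F11, and K2CO3 in MeOH removes the acetate to give 17.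

Step 11. The β-branched ylide may add slowly, so that enolisation and β-elimination of the peroxy aldehyde, or oxygen transfer from the peroxide to the ylide phosphorus, compete; slow salt formation in step 5 would add to this. The fallback replaces the phosphorus ylide by a sulfonyl carbanion, sets out from 9 and returns at 21. Thiolate displacement (1-phenyl-1H-tetrazole-5-thiol, K2CO3, DMF) gives ethyl (2E,10S)-2,6,10-trimethyl-11-[(1-phenyl-1H-tetrazol-5-yl)sulfanyl]undec-2-enoate F12, and (NH4)6Mo7O24/H2O2 gives the sulfone, ethyl (2E,10S)-2,6,10-trimethyl-11-[(1-phenyl-1H-tetrazol-5-yl)sulfonyl]undec-2-enoate F13. Julia–Kocienski olefination with 18 (KN(SiMe3)2, DME, −60 °C) should give ethyl (2E,10S,11E,14S)-14-[(2-methoxypropan-2-yl)peroxy]-2,6,10,14,18-pentamethylnonadeca-2,11,17-trienoate F14, and diimide reduction as in step 12 gives 21.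

**Further compounds**

F1 | step 14 | methyl (2E,6S)-8-hydroxy-6-[(2-methoxypropan-2-yl)peroxy]-2,6-dimethyloct-2-enoate | COC(=O)/C(C)=C/CC[C@@](C)(CCO)OOC(C)(C)OC
F2 | step 14 | methyl (2E,6S)-6-[(2-methoxypropan-2-yl)peroxy]-2,6-dimethyl-8-oxooct-2-enoate | COC(=O)/C(C)=C/CC[C@@](C)(CC=O)OOC(C)(C)OC
F3 | step 14 | [(2R)-3-hydroxy-2-methylpropyl]triphenylphosphonium bromide | OC[C@@H](C)C[P+](c1ccccc1)(c1ccccc1)c1ccccc1.[Br-]
F4 | step 14 | {(2S)-2-methyl-3-[(1-phenyl-1H-tetrazol-5-yl)sulfanyl]propyl}triphenylphosphonium bromide | c1ccccc1-n1nnnc1SC[C@@H](C)C[P+](c1ccccc1)(c1ccccc1)c1ccccc1.[Br-]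
F5 | step 14 | methyl (2E,6S,8Z,10S)-6-[(2-methoxypropan-2-yl)peroxy]-2,6,10-trimethyl-11-[(1-phenyl-1H-tetrazol-5-yl)sulfanyl]undeca-2,8-dienoate | COC(=O)/C(C)=C/CC[C@@](C)(C/C=C\[C@H](C)CSc1nnnn1-c1ccccc1)OOC(C)(C)OC
F6 | step 14 | methyl (2E,6S,8Z,10S)-6-[(2-methoxypropan-2-yl)peroxy]-2,6,10-trimethyl-11-[(1-phenyl-1H-tetrazol-5-yl)sulfonyl]undeca-2,8-dienoate | COC(=O)/C(C)=C/CC[C@@](C)(C/C=C\[C@H](C)CS(=O)(=O)c1nnnn1-c1ccccc1)OOC(C)(C)OC
F7 | step 14 | methyl (2E,6S,8Z,10R,11E,14S)-6,14-bis[(2-methoxypropan-2-yl)peroxy]-2,6,10,14,18-pentamethylnonadeca-2,8,11,17-tetraenoate | COC(=O)/C(C)=C/CC[C@@](C)(C/C=C\[C@H](C)/C=C/C[C@](C)(CCC=C(C)C)OOC(C)(C)OC)OOC(C)(C)OC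
F8 | step 14 | methyl (2E,6R,10R,14R)-6,14-bis[(2-methoxypropan-2-yl)peroxy]-2,6,10,14,18-pentamethylnonadeca-2,17-dienoate | COC(=O)/C(C)=C/CC[C@@](C)(CCC[C@H](C)CCC[C@](C)(CCC=C(C)C)OOC(C)(C)OC)OOC(C)(C)OC
F9 | step 14 | methyl (2E,6R,10R,14R)-6,14-dihydroperoxy-2,6,10,14,18-pentamethylnonadeca-2,17-dienoate | COC(=O)/C(C)=C/CC[C@@](C)(CCC[C@H](C)CCC[C@](C)(CCC=C(C)C)OO)OO
F10 | step 9 | (3S)-3-hydroperoxy-3,7-dimethyloct-6-en-1-yl acetate | CC(=O)OCC[C@@](C)(OO)CCC=C(C)C
F11 | step 9 | (3S)-3-[(2-methoxypropan-2-yl)peroxy]-3,7-dimethyloct-6-en-1-yl acetate | CC(=O)OCC[C@@](C)(OOC(C)(C)OC)CCC=C(C)C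
F12 | step 11 | ethyl (2E,10S)-2,6,10-trimethyl-11-[(1-phenyl-1H-tetrazol-5-yl)sulfanyl]undec-2-enoate (C6 epimers) | CCOC(=O)/C(C)=C/CCC(C)CCC[C@H](C)CSc1nnnn1-c1ccccc1
F13 | step 11 | ethyl (2E,10S)-2,6,10-trimethyl-11-[(1-phenyl-1H-tetrazol-5-yl)sulfonyl]undec-2-enoate (C6 epimers) | CCOC(=O)/C(C)=C/CCC(C)CCC[C@H](C)CS(=O)(=O)c1nnnn1-c1ccccc1
F14 | step 11 | ethyl (2E,10S,11E,14S)-14-[(2-methoxypropan-2-yl)peroxy]-2,6,10,14,18-pentamethylnonadeca-2,11,17-trienoate (C6 epimers) | CCOC(=O)/C(C)=C/CCC(C)CCC[C@H](C)/C=C/C[C@](C)(CCC=C(C)C)OOC(C)(C)OC
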